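The target is cut at the methylene bridge into chromene 9 and the (R)-configured acetylfilicinic-type acid 20, joined last through an ortho-quinone methide. Everything rests on building the 2H-pyran ring on a finished arene: the key step exploits the ortho relation of benzylic C4 (on C4a) and O1 (on C8a). In one operation the free phenol oxygen steers a 2-methylpropenyl group from boron onto the iminium carbon (C4–C3), the amine leaves, and the same oxygen closes O1–C2 by oxa-6π electrocyclisation. The precursor is a pyran-free 3-hexanoyl-2-hydroxy-4,6-bis(methoxymethoxy)benzaldehyde. The quaternary stereocentre stems from an asymmetric phase-transfer geranylation of a mixed malonate, carried into the ring by a polyketide-like Claisen closure.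

Key step: step 3

Assumption: the (S,S)-catalyst of step 6 is taken, by analogy with simple allylic and benzylic bromides, to give (S)-14; if the sense proves opposite, the (R,R)-catalyst is used and nothing else changes; β-triketone rings are drawn in the tautomer of the target.

Step 1
Reactants: 1 2,4,6-trihydroxybenzaldehyde; 2 hexanoyl chloride
Product: 3 3-hexanoyl-2,4,6-trihydroxybenzaldehyde
Conditions: AlCl3 (4 equiv), CH2Cl2/PhNO2, 0 to 45 °C; then ice, 1 M HCl
Reagents that add atoms: none
Why: Friedel–Crafts C-acylation: three OH donors keep the formyl-bearing ring nucleophilic, the two free positions are equivalent by symmetry so only one ketone can form, and the product, chelated to aluminium through two carbonyl groups, is too deactivated for a second acylation.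

Step 2
Reactants: 3 3-hexanoyl-2,4,6-trihydroxybenzaldehyde
Product: 4 3-hexanoyl-2-hydroxy-4,6-bis(methoxymethoxy)benzaldehyde
Conditions: MOMCl (2.2 equiv), iPr2NEt (2.5 equiv), CH2Cl2, 0 °C to rt
Reagents that add atoms: chloromethyl methyl ether (MOMCl), COCCl
Why: Selective O-alkylation (MOM protection): the OH at C2 is wedged between the formyl- and hexanoyl-bearing carbons and stays chelated, so the two less hindered OH groups at C4 and C6 should be etherified first and the reaction can be stopped at the bis-ether.

Step 3
Reactants: 4 3-hexanoyl-2-hydroxy-4,6-bis(methoxymethoxy)benzaldehyde; 5 2-methylprop-1-en-1-ylboronic acid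
Product: 8 1-[5,7-bis(methoxymethoxy)-2,2-dimethyl-2H-chromen-8-yl]hexan-1-one, via Petasis allylic amine 6 (not isolated), via vinyl ortho-quinone methide 7 (not isolated)
Conditions: 5 (1.5 equiv), Bn2NH (0.4 equiv), 1,4-dioxane, 90 °C, argon
Reagents that add atoms: none
Why: Catalytic Petasis borono-Mannich reaction followed by amine elimination and oxa-6π electrocyclisation, the known route from salicylaldehydes and alkenylboronic acids to 2H-chromenes: Bn2NH condenses with the formyl group, the free C2 phenol binds 5 as a boronate and hands the 2-methylpropenyl group intramolecularly to the iminium carbon (C4–C3 bond, amine 6). The two alkoxy groups ortho and para to the benzylic carbon make the C–N bond labile, so at 90 °C 6 should lose Bn2NH, which re-enters the cycle, and give the vinyl ortho-quinone methide 7. The 2H-pyran ring then closes by thermal disrotatory 6π electrocyclisation of the 1-oxatriene O=C8a–C4a=C4–C3=C2, which forms O1–C2 and restores the arene as the driving force. No stereocentre remains, because the benzylic centre of 6 is erased in 7 and C2 carries two methyl groups. The step needs regioselectivity between the two oxygens that flank the formyl carbon and chemoselectivity for the aldehyde over the ketone; the first is secured because only the oxygen next to the hexanoyl carbon is free, while the other is a MOM ether that can neither bind boron nor become a quinone methide carbonyl, and the second because the di-ortho-substituted aryl ketone does not form an iminium ion with a secondary amine.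

Step 4
Reactants: 8 1-[5,7-bis(methoxymethoxy)-2,2-dimethyl-2H-chromen-8-yl]hexan-1-one
Product: 9 1-(5,7-dihydroxy-2,2-dimethyl-2H-chromen-8-yl)hexan-1-one
Conditions: 3 M aq HCl (cat. amount), MeOH, 50 °C
Reagents that add atoms: none
Why: Acid-catalysed acetal exchange (MOM cleavage): the large excess of methanol carries the formaldehyde unit off as dimethoxymethane so that the nucleophilic C6–H is not attacked, and the 2,2-dimethylchromene olefin and the chelated ketone tolerate dilute acid.

Step 5
Reactants: 10 3-(tert-butoxy)-2-methyl-3-oxopropanoic acid; 11 2,2-diphenylethanol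
Product: 12 1-tert-butyl 3-(2,2-diphenylethyl) 2-methylpropanedioate
Conditions: EDC·HCl, DMAP (cat.), CH2Cl2, 0 °C to rt
Reagents that add atoms: none
Why: Steglich-type carbodiimide esterification of a primary alcohol, mild enough to leave the tert-butyl ester and the malonic half-acid intact; the α-stereocentre of 12 is labile and without consequence.

Step 6
Reactants: 12 1-tert-butyl 3-(2,2-diphenylethyl) 2-methylpropanedioate; 13 geranyl bromide
Product: 14 1-tert-butyl 3-(2,2-diphenylethyl) (2S)-2-[(2E)-3,7-dimethylocta-2,6-dienyl]-2-methylpropanedioate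
Conditions: (S,S)-3,4,5-trifluorophenyl-NAS bromide (C56H34BrF6N, N-spiro bis(binaphthyl)azepinium bromide, 5 mol %), 50% aq KOH, toluene, −40 °C
Reagents that add atoms: none
Why: Asymmetric phase-transfer SN2 alkylation of an α-methylmalonate enolate: in the tight ion pair with the C2-symmetric chiral ammonium cation the bulky tert-butyl and the flat diphenylethyl ester are told apart, one enolate face stays open to the primary allylic bromide and sets the quaternary centre as (S), and attack at the unhindered CH2 terminus keeps the (E)-olefin.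

Step 7
Reactants: 14 1-tert-butyl 3-(2,2-diphenylethyl) (2S)-2-[(2E)-3,7-dimethylocta-2,6-dienyl]-2-methylpropanedioate
Product: 16 (2R,4E)-2-[(2,2-diphenylethoxy)carbonyl]-2,5,9-trimethyldeca-4,8-dienoic acid, via trimethylsilyl ester 15 (not isolated)
Conditions: TMSOTf (Me3SiOSO2CF3), 2,6-lutidine, CH2Cl2, 0 °C to rt; then aq citric acid
Reagents that add atoms: none
Why: Silyl triflate-mediated tert-butyl ester cleavage (loss of isobutene from the O-silylated ester) under lutidine buffering offers no free Brønsted acid to the trisubstituted olefins, leaves the primary ester alone and does not touch the quaternary centre, whose descriptor changes to (R) only through the priority rules.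

Step 8
Reactants: 16 (2R,4E)-2-[(2,2-diphenylethoxy)carbonyl]-2,5,9-trimethyldeca-4,8-dienoic acid; 17 pentane-2,4-dione
Product: 20 (4R)-2-acetyl-4-[(2E)-3,7-dimethylocta-2,6-dienyl]-3,5-dihydroxy-4-methylcyclohexa-2,5-dien-1-one, via acyl imidazolide 18 (not isolated), via open-chain triketo ester 19 (not isolated)
Conditions: 1,1'-carbonyldiimidazole, THF, rt; cannulate into 17 (3.5 equiv)/LDA (7 equiv), THF, −78 to 0 °C; then MeOH, 50 °C; 1 M HCl work-up
Reagents that add atoms: none
Why: Acylation of a β-diketone dianion at its terminal carbon followed by a Dieckmann-type, polyketide-like Claisen cyclisation: the imidazolide is the most electrophilic carbonyl and takes the more reactive terminal carbanion, the quaternary C2 of 19 rules out the aldol mode, any enol lactone is reopened by methoxide, the ring closes 6-exo-trig from the carbon between the two ketones onto the ester because the β-triketone enolate is the thermodynamic sink, and since the acid carbon becomes C5 and the ester carbon C3 of 20 the stereocentre is carried over unchanged.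

Step 9
Reactants: 9 1-(5,7-dihydroxy-2,2-dimethyl-2H-chromen-8-yl)hexan-1-one; 20 (4R)-2-acetyl-4-[(2E)-3,7-dimethylocta-2,6-dienyl]-3,5-dihydroxy-4-methylcyclohexa-2,5-dien-1-one
Product: 23 target (4R)-2-acetyl-4-[(2E)-3,7-dimethylocta-2,6-dienyl]-6-[(8-hexanoyl-5,7-dihydroxy-2,2-dimethyl-2H-chromen-6-yl)methyl]-3,5-dihydroxy-4-methylcyclohexa-2,5-dien-1-one, via Mannich base 21 (not isolated), via ortho-quinone methide 22 (not isolated)
Conditions: 9, dimethylmethyleneiminium iodide (1.0 equiv), MeCN, rt; then 20 (1.0 equiv), iPr2NEt (1.1 equiv), 70 °C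
Reagents that add atoms: dimethylmethyleneiminium iodide (Eschenmoser's salt), C=[N+](C)C.[I-]
Why: Mannich aminomethylation followed by ortho-quinone methide Michael addition: the only free arene position of 9 (C6, between two OH groups) takes the iminium ion, the acidic β-triketone 20 protonates the amine of 21 and so triggers loss of Me2NH to 22, whose exocyclic CH2 is captured by the soft C6 enolate carbon of 20 with rearomatisation, and the quaternary stereocentre is not involved.

Compound list
1 | 2,4,6-trihydroxybenzaldehyde | O=Cc1c(O)cc(O)cc1O | starting material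
2 | hexanoyl chloride | CCCCCC(=O)Cl | starting material
3 | 3-hexanoyl-2,4,6-trihydroxybenzaldehyde | CCCCCC(=O)c1c(O)cc(O)c(C=O)c1O | intermediate
4 | 3-hexanoyl-2-hydroxy-4,6-bis(methoxymethoxy)benzaldehyde | CCCCCC(=O)c1c(O)c(C=O)c(OCOC)cc1OCOC | intermediate
5 | 2-methylprop-1-en-1-ylboronic acid | CC(C)=CB(O)O | starting material
6 | 1-{3-[1-(dibenzylamino)-3-methylbut-2-enyl]-2-hydroxy-4,6-bis(methoxymethoxy)phenyl}hexan-1-one (racemic, not isolated) | CCCCCC(=O)c1c(O)c(C(C=C(C)C)N(Cc2ccccc2)Cc2ccccc2)c(OCOC)cc1OCOC | intermediate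
7 | 2-hexanoyl-3,5-bis(methoxymethoxy)-6-(3-methylbut-2-enylidene)cyclohexa-2,4-dien-1-one (not isolated) | CCCCCC(=O)C1=C(OCOC)C=C(OCOC)C(=CC=C(C)C)C1=O | intermediate
8 | 1-[5,7-bis(methoxymethoxy)-2,2-dimethyl-2H-chromen-8-yl]hexan-1-one | CCCCCC(=O)c1c(OCOC)cc(OCOC)c2c1OC(C)(C)C=C2 | intermediate
9 | 1-(5,7-dihydroxy-2,2-dimethyl-2H-chromen-8-yl)hexan-1-one | CCCCCC(=O)c1c(O)cc(O)c2c1OC(C)(C)C=C2 | intermediate
10 | 3-(tert-butoxy)-2-methyl-3-oxopropanoic acid | CC(C(=O)O)C(=O)OC(C)(C)C | starting material
11 | 2,2-diphenylethanol | OCC(c1ccccc1)c1ccccc1 | starting material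
12 | 1-tert-butyl 3-(2,2-diphenylethyl) 2-methylpropanedioate (racemic, labile centre) | CC(C(=O)OC(C)(C)C)C(=O)OCC(c1ccccc1)c1ccccc1 | intermediate
13 | geranyl bromide, (2E)-1-bromo-3,7-dimethylocta-2,6-diene | BrC/C=C(\C)CCC=C(C)C | starting material
14 | 1-tert-butyl 3-(2,2-diphenylethyl) (2S)-2-[(2E)-3,7-dimethylocta-2,6-dienyl]-2-methylpropanedioate | CC(C)(C)OC(=O)[C@@](C)(C/C=C(\C)CCC=C(C)C)C(=O)OCC(c1ccccc1)c1ccccc1 | intermediate
15 | 1-(2,2-diphenylethyl) 3-(trimethylsilyl) (2S)-2-[(2E)-3,7-dimethylocta-2,6-dienyl]-2-methylpropanedioate (not isolated) | C[Si](C)(C)OC(=O)[C@@](C)(C/C=C(\C)CCC=C(C)C)C(=O)OCC(c1ccccc1)c1ccccc1 | intermediate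
16 | (2R,4E)-2-[(2,2-diphenylethoxy)carbonyl]-2,5,9-trimethyldeca-4,8-dienoic acid | OC(=O)[C@@](C)(C/C=C(\C)CCC=C(C)C)C(=O)OCC(c1ccccc1)c1ccccc1 | intermediate
17 | pentane-2,4-dione (acetylacetone) | CC(=O)CC(C)=O | starting material
18 | 2,2-diphenylethyl (2R,4E)-2-(imidazole-1-carbonyl)-2,5,9-trimethyldeca-4,8-dienoate (not isolated) | O=C(n1ccnc1)[C@@](C)(C/C=C(\C)CCC=C(C)C)C(=O)OCC(c1ccccc1)c1ccccc1 | intermediate
19 | 2,2-diphenylethyl (2R)-2-[(2E)-3,7-dimethylocta-2,6-dienyl]-2-methyl-3,5,7-trioxooctanoate (not isolated) | CC(=O)CC(=O)CC(=O)[C@@](C)(C/C=C(\C)CCC=C(C)C)C(=O)OCC(c1ccccc1)c1ccccc1 | intermediate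
20 | (4R)-2-acetyl-4-[(2E)-3,7-dimethylocta-2,6-dienyl]-3,5-dihydroxy-4-methylcyclohexa-2,5-dien-1-one | O=C1C=C(O)[C@@](C)(C/C=C(\C)CCC=C(C)C)C(O)=C1C(C)=O | intermediate
21 | 1-{6-[(dimethylamino)methyl]-5,7-dihydroxy-2,2-dimethyl-2H-chromen-8-yl}hexan-1-one (not isolated) | CCCCCC(=O)c1c(O)c(CN(C)C)c(O)c2c1OC(C)(C)C=C2 | intermediate
22 | 8-hexanoyl-7-hydroxy-2,2-dimethyl-6-methylidene-2H-chromen-5(6H)-one (not isolated) | CCCCCC(=O)C1=C(O)C(=C)C(=O)C2=C1OC(C)(C)C=C2 | intermediate
23 | (4R)-2-acetyl-4-[(2E)-3,7-dimethylocta-2,6-dienyl]-6-[(8-hexanoyl-5,7-dihydroxy-2,2-dimethyl-2H-chromen-6-yl)methyl]-3,5-dihydroxy-4-methylcyclohexa-2,5-dien-1-one | CCCCCC(=O)c1c(O)c(CC2=C(O)[C@@](C)(C/C=C(\C)CCC=C(C)C)C(O)=C(C(C)=O)C2=O)c(O)c2c1OC(C)(C)C=C2 | target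

Total step count: 9. Longest linear sequence: 5 steps (steps 1, 2, 3, 4, 9 or steps 5, 6, 7, 8, 9).

Steps most likely to fail

Risk 1, step 3 (key step). Iminium formation at the doubly ortho-substituted, strongly chelated aldehyde may be too slow. Protodeboronation of 5 would then use up the alkenyl donor before transfer. The fallback replaces the boron-to-iminium transfer by a carbanion addition. It sets out from 4, which is treated with 2-methylprop-1-enylmagnesium bromide (2.2 equiv, THF, −78 to 0 °C; the first equivalent is spent on the phenol). This should give the benzylic allylic alcohol 1-[2-hydroxy-3-(1-hydroxy-3-methylbut-2-enyl)-4,6-bis(methoxymethoxy)phenyl]hexan-1-one F1. Warming it with pyridinium p-toluenesulfonate in toluene ionises the alcohol to the same quinone methide 7. Electrocyclisation brings the sequence back to the route at 8.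

Risk 2, step 8. The dianion may attack the ester instead of the imidazolide. Methoxide may cleave the open chain by retro-Claisen reaction, or O-acylation may persist. The fallback reverses the order in which the two ring bonds are made, using the other ester of the same malonate, so the same enantiomer results.
- It sets out from 14, whose primary ester is saponified (KOH, MeOH) to (2S,4E)-2-(tert-butoxycarbonyl)-2,5,9-trimethyldeca-4,8-dienoic acid F2.
- 1-Chloro-N,N,2-trimethylpropenylamine converts it under neutral conditions into the acid chloride tert-butyl (2R,4E)-2-(chlorocarbonyl)-2,5,9-trimethyldeca-4,8-dienoate F3.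
- Soft enolisation of 17 (MgCl2, Et3N, CH2Cl2) then gives, by C-acylation at the central carbon, the triacylmethane tert-butyl (2S)-4-acetyl-2-[(2E)-3,7-dimethylocta-2,6-dienyl]-2-methyl-3,5-dioxohexanoate F4.
- LDA (3 equiv) forms its terminal enolate, which closes onto the tert-butyl ester in a Dieckmann reaction. The sequence comes back to the route at 20.

Risk 3, step 9. At 70 °C the methylene bridge may exchange by retro-Michael fragmentation, which would scramble the two halves into symmetrical dimers. In addition, 22 may be trapped by unreacted 9. The fallback takes the bridge carbon from an aldehyde and forms the bond reductively at room temperature. It sets out from 9, which is formylated at C6 (POCl3, DMF, EtOAc, 0 °C to rt) to 8-hexanoyl-5,7-dihydroxy-2,2-dimethyl-2H-chromene-6-carbaldehyde F5. A three-component reductive alkylation with 20, L-proline (cat.) and the Hantzsch ester in CH2Cl2 then passes through the Knoevenagel adduct (4S)-2-acetyl-4-geranyl-6-[(8-hexanoyl-5,7-dihydroxy-2,2-dimethyl-2H-chromen-6-yl)methylidene]-3-hydroxy-4-methylcyclohex-2-ene-1,5-dione F6. This adduct is reduced in situ by hydride transfer, and the sequence comes back to the route at 23.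

Further compounds
F1 | step 3 | 1-[2-hydroxy-3-(1-hydroxy-3-methylbut-2-enyl)-4,6-bis(methoxymethoxy)phenyl]hexan-1-one (racemic) | CCCCCC(=O)c1c(O)c(C(O)C=C(C)C)c(OCOC)cc1OCOC
F2 | step 8 | (2S,4E)-2-(tert-butoxycarbonyl)-2,5,9-trimethyldeca-4,8-dienoic acid | CC(C)(C)OC(=O)[C@@](C)(C/C=C(\C)CCC=C(C)C)C(=O)O
F3 | step 8 | tert-butyl (2R,4E)-2-(chlorocarbonyl)-2,5,9-trimethyldeca-4,8-dienoate | CC(C)(C)OC(=O)[C@@](C)(C/C=C(\C)CCC=C(C)C)C(=O)Cl
F4 | step 8 | tert-butyl (2S)-4-acetyl-2-[(2E)-3,7-dimethylocta-2,6-dienyl]-2-methyl-3,5-dioxohexanoate | CC(C)(C)OC(=O)[C@@](C)(C/C=C(\C)CCC=C(C)C)C(=O)C(C(C)=O)C(C)=O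
F5 | step 9 | 8-hexanoyl-5,7-dihydroxy-2,2-dimethyl-2H-chromene-6-carbaldehyde | CCCCCC(=O)c1c(O)c(C=O)c(O)c2c1OC(C)(C)C=C2
F6 | step 9 | (4S)-2-acetyl-4-geranyl-6-[(8-hexanoyl-5,7-dihydroxy-2,2-dimethyl-2H-chromen-6-yl)methylidene]-3-hydroxy-4-methylcyclohex-2-ene-1,5-dione | CCCCCC(=O)c1c(O)c(C=C2C(=O)[C@@](C)(C/C=C(\C)CCC=C(C)C)C(O)=C(C(C)=O)C2=O)c(O)c2c1OC(C)(C)C=C2
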